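(Its constants are invented; what happens was integrated by code.)

We have a coin to toss.

    partner + catalyst intermediate → free catalyst + product (k1 = 8.3 L mol⁻¹ s⁻¹)
    free catalyst + open intermediate ⇌ catalyst intermediate (K2 = 10 L mol⁻¹, k2 = 78 L mol⁻¹ s⁻¹)
    starting material + free catalyst ⇌ free catalyst + open intermediate (K3 = 1.1, k3 = 5.6 L mol⁻¹ s⁻¹)

starting material 0.10 M; partner 0.800 equiv; free catalyst 1 mol%; time 2.5 min

* share of the starting material used up at 2.5 min
* product at 2.5 min, in percent of the starting material charged
* open intermediate at 2.5 min, in percent of the starting material charged

First question: where does a departing open intermediate go? With free catalyst it returns to starting material at constant 5.09 L mol⁻¹ s⁻¹. Otherwise free catalyst captures it as catalyst intermediate, which falls back at 7.80 s⁻¹, faster than it goes on with partner as charged, at 0.664 s⁻¹. This is a pre-equilibrium, and the onward constant is 6.12 L mol⁻¹ s⁻¹. Both exits carry c(free catalyst), which cancels in the onward share 0.546: the part of departing open intermediate that goes on to product and not back. An even toss is the middle of this scale, and we stand near half.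

Second question: how long does the toss run? Step 3 and the onward route both run in proportion to c(free catalyst), so the clock is its integral over time. At its own equilibrium step 3 would put 52.4% of the charge into open intermediate, and we guess that c(open intermediate) averages half of that, 0.0262 M, which leaves a free share of 0.792 and a clock of 0.119 M·s.

Starting material and open intermediate then form two linear boxes, with rate constants 14.4 L mol⁻¹ s⁻¹ and 2.37 L mol⁻¹ s⁻¹. Our reckoning gives conversion 39.9%, product 13.3% and open intermediate 26.7%.

The forecast gives 41.5%, 13.3% and 28%, holding that “the open intermediate builds to about twice the product”. The flask gives 41.5%, 13.6% and 27.7%.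

Up to 2.5 min in this flask, step 3 ran back for 23% of its forward turnover, which on a net 41.5% returned 12.3% of the charge against 13.6% gone on to product, so the onward share read there is 0.524, beside the 0.546 reckoned with partner as charged. In the neighbour flask with 0.060 M of starting material, the onward share reckoned the same way is lower, 0.427, and that flask holds 26.4% open intermediate beside 4.82% product.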